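**Plan**

- Ring numbering used throughout, also for the open-chain intermediates: C1 = epoxide CH, C2 = epoxide C(Me), C3–C5 = the three CH2, C6 = CMe2, C7 = CH–O, C8=C9(Me) = E-olefin, C10 and C11 = CH2.
- Retrosynthesis: the ring bond C4–C5 is cut as the saturated form of a C4=C5 olefin made by ring-closing metathesis. Then the epoxide oxygen and the C7–O acyl bond are removed, C6–C7 is cut (reverse prenylation of an enal) and C3–C4 is cut (allyl–vinyl coupling). The chain C7–C3 with both E-olefins is geranyl acetate.
- Forward: geranyl acetate is oxidised at its E-methyl group (future C3), vinylated, turned into the enal, reverse-prenylated, acylated and epoxidised. The 11-membered carbocycle then closes in one event and the helper olefin is saturated.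
- Feature that makes the event possible: C4–C5 is the only ring bond between two unfunctionalised CH2 groups and lies next to the quaternary C6, so both of its carbons can enter as terminal vinyl groups (on C6 by reverse prenylation, on C3 by coupling). The E-C8=C9 olefin and the trans C1–C2 epoxide cannot lie in a 7- or 8-membered ring, so only the 11-membered ring can close.
- Stereochemistry: C7 (S) by Brown reverse prenylation with isopinocampheyl groups of the (−)-α-pinene series; C1 and C2 (R,R) by Shi epoxidation of the E-olefin. The geometry of that olefin and of C8=C9 comes from geranyl acetate.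

Key step: step 9

Remark: (+)-Ipc2BH (made from (−)-α-pinene) and the D-fructose-derived Shi ketone are taken as purchased reagents.

**Route**

Step 1
Reactants: 1 geranyl acetate
Product: 2 (2E,6E)-8-hydroxy-3,7-dimethylocta-2,6-dien-1-yl acetate
Conditions: SeO2 (0.1 equiv), t-BuOOH (70% aq.), salicylic acid (0.1 equiv), CH2Cl2, rt
Reagents that add atoms: tert-butyl hydroperoxide CC(C)(C)OO (oxygen source, passed on by the SeO2 catalyst O=[Se]=O)
Why: Catalytic SeO2 allylic oxidation (ene reaction, then [2,3]-sigmatropic shift) is selective for the E-methyl group of the electron-rich 6,7-olefin, the 2,3-olefin being deactivated by the allylic acetate, and keeps both olefin geometries; no stereocenter is formed.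

Step 2
Reactants: 2 (2E,6E)-8-hydroxy-3,7-dimethylocta-2,6-dien-1-yl acetate
Product: 3 (2E,6E)-8-bromo-3,7-dimethylocta-2,6-dien-1-yl acetate
Conditions: CBr4, PPh3, CH2Cl2, 0 °C
Reagents that add atoms: carbon tetrabromide BrC(Br)(Br)Br
Why: The Appel reaction turns the primary allylic alcohol into the bromide under neutral conditions by SN2 displacement of the oxyphosphonium group, without allylic shift and without harm to the acetate.

Step 3
Reactants: 3 (2E,6E)-8-bromo-3,7-dimethylocta-2,6-dien-1-yl acetate; 4 tributyl(vinyl)stannane
Product: 5 (2E,6E)-3,7-dimethyldeca-2,6,9-trien-1-yl acetate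
Conditions: Pd2(dba)3 (2.5 mol%), tri(2-furyl)phosphine (10 mol%), THF, 45 °C
Reagents that add atoms: none
Why: Stille allyl–vinyl coupling: zerovalent palladium inserts into the allylic bromide far faster than it ionises the allylic acetate, and the vinyl group is delivered to the unsubstituted terminus of the π-allyl complex, which gives the skipped diene (C3–C4 bond) with the E-olefin intact.

Step 4
Reactants: 5 (2E,6E)-3,7-dimethyldeca-2,6,9-trien-1-yl acetate
Product: 6 (2E,6E)-3,7-dimethyldeca-2,6,9-trien-1-ol
Conditions: K2CO3 (0.2 equiv), MeOH, rt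
Reagents that add atoms: none
Why: Base-catalysed transesterification with methanol removes the acetate and leaves the three olefins untouched.

Step 5
Reactants: 6 (2E,6E)-3,7-dimethyldeca-2,6,9-trien-1-ol
Product: 7 (2E,6E)-3,7-dimethyldeca-2,6,9-trienal
Conditions: activated MnO2 (excess), CH2Cl2, rt
Reagents that add atoms: none
Why: MnO2 oxidises allylic alcohols selectively to enals under neutral conditions, without over-oxidation, E/Z isomerisation of the 2,3-olefin or migration of the skipped diene.

Step 6
Reactants: 7 (2E,6E)-3,7-dimethyldeca-2,6,9-trienal; 8 3-methylbuta-1,2-diene; 9 (+)-diisopinocampheylborane, (+)-Ipc2BH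
Product: 12 (4S,5E,9E)-3,3,6,10-tetramethyltrideca-1,5,9,12-tetraen-4-ol, via prenyldiisopinocampheylborane 10 (not isolated), via diisopinocampheylborinate of the carbinol 11 (not isolated)
Conditions: 8, 9, THF, −25 °C; then 7, Et2O, −78 °C; then 3 M NaOH, 30% H2O2, 0 °C to rt
Reagents that add atoms: none
Why: Brown reverse prenylation (allylboration): hydroboration of the allene gives the prenylborane, whose γ-carbon adds 1,2 to the enal through a closed six-membered chair transition state so that the CMe2–vinyl unit (C6, C5) is created, and the isopinocampheyl groups of the (−)-α-pinene series direct the attack to the Re face of the aldehyde, which sets C7 as (S).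

Step 7
Reactants: 12 (4S,5E,9E)-3,3,6,10-tetramethyltrideca-1,5,9,12-tetraen-4-ol; 13 4-methoxybenzoyl chloride
Product: 14 (4S,5E,9E)-3,3,6,10-tetramethyltrideca-1,5,9,12-tetraen-4-yl 4-methoxybenzoate
Conditions: Et3N, DMAP (0.2 equiv), CH2Cl2, 0 to 40 °C
Reagents that add atoms: none
Why: DMAP-catalysed acylation (acylpyridinium transfer) esterifies the hindered secondary allylic alcohol without touching its stereocenter and installs the final acyl group, which from here on also deactivates the neighbouring C8=C9 olefin.

Step 8
Reactants: 14 (4S,5E,9E)-3,3,6,10-tetramethyltrideca-1,5,9,12-tetraen-4-yl 4-methoxybenzoate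
Product: 15 (4S,5E)-3,3,6-trimethyl-8-[(2R,3R)-3-methyl-3-(prop-2-en-1-yl)oxiran-2-yl]octa-1,5-dien-4-yl 4-methoxybenzoate
Conditions: D-fructose-derived Shi ketone (0.3 equiv), Oxone (2KHSO5·KHSO4·K2SO4), K2CO3, Bu4NHSO4 (cat.), Na2B4O7 buffer with Na2EDTA, MeCN–CH2(OMe)2–H2O, 0 °C
Reagents that add atoms: potassium peroxymonosulfate (active part of Oxone) [K+].[O-]S(=O)(=O)OO
Why: Shi asymmetric epoxidation: the chiral dioxirane transfers oxygen through a spiro transition state to the only electron-rich, unhindered trisubstituted olefin (C1=C2; C8=C9 is deactivated by the allylic ester and shielded by C6, the vinyl groups are far slower), stereospecifically syn, so the E-geometry gives the trans-epoxide and catalyst control should give (1R,2R).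

Step 9
Reactants: 15 (4S,5E)-3,3,6-trimethyl-8-[(2R,3R)-3-methyl-3-(prop-2-en-1-yl)oxiran-2-yl]octa-1,5-dien-4-yl 4-methoxybenzoate
Product: 16 (1R,4E,6S,8E,11R)-4,7,7,11-tetramethyl-12-oxabicyclo[9.1.0]dodeca-4,8-dien-6-yl 4-methoxybenzoate
Conditions: second-generation Grubbs catalyst RuCl2(=CHPh)(H2IMes)(PCy3) (10 mol% in two portions), CH2Cl2 (0.001 M), 40 °C, slow addition of 15, argon sparge
Reagents that add atoms: none
Why: Chauvin olefin metathesis: the ruthenium benzylidene first exchanges onto the unhindered allyl terminus (C4), the new alkylidene adds [2+2] to the vinyl group on C6, and cycloreversion of the ruthenacyclobutane expels ethene and leaves the C4=C5 olefin (ring-closing metathesis). The closest known reaction type is ring-closing metathesis to 11-membered humulane-type carbocycles at the olefin next to the gem-dimethyl carbon. The one ring closed is the 11-membered carbocycle, formed directly from the open chain by head-to-tail union of its two terminal olefins (a macrocyclisation, not a ring expansion). No stereocenter is formed; C7, C1 and C2 are set beforehand and lie away from the metal, and the geometry of the new olefin (E expected) is of no consequence because step 10 saturates it. The step needs cyclisation to win over oligomerisation and needs the two terminal olefins to react alone: high dilution with slow addition serves the first, as do the gem-dimethyl group at C6 (it bends the chain and makes its vinyl group too hindered to homodimerise) and the rigid E-olefin and trans-epoxide; the trisubstituted C8=C9 olefin is inert to the catalyst, and a 7- or 8-membered closure onto it would have to hold the trans-epoxide or the E-olefin in a small ring.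

Step 10
Reactants: 16 (1R,4E,6S,8E,11R)-4,7,7,11-tetramethyl-12-oxabicyclo[9.1.0]dodeca-4,8-dien-6-yl 4-methoxybenzoate
Product: 17 (1R,4E,6S,11R)-4,7,7,11-tetramethyl-12-oxabicyclo[9.1.0]dodec-4-en-6-yl 4-methoxybenzoate
Conditions: 2-nitrobenzenesulfonylhydrazide (excess, in portions), Et3N, CH2Cl2, rt
Reagents that add atoms: none
Why: Chemoselective diimide reduction: diimide, formed in the flask from the sulfonylhydrazide, transfers two hydrogens in a concerted syn fashion to the strained disubstituted C4=C5 olefin much faster than to the hindered trisubstituted C8=C9 olefin and is inert to the epoxide and ester, so C4–C5 becomes CH2–CH2 and no stereocenter is touched.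

**Compound list**

1 | geranyl acetate, (2E)-3,7-dimethylocta-2,6-dien-1-yl acetate | CC(=O)OC/C=C(\C)CCC=C(C)C | starting material
2 | (2E,6E)-8-hydroxy-3,7-dimethylocta-2,6-dien-1-yl acetate | CC(=O)OC/C=C(\C)CC/C=C(\C)CO | intermediate
3 | (2E,6E)-8-bromo-3,7-dimethylocta-2,6-dien-1-yl acetate | CC(=O)OC/C=C(\C)CC/C=C(\C)CBr | intermediate
4 | tributyl(vinyl)stannane | C=C[Sn](CCCC)(CCCC)CCCC | starting material
5 | (2E,6E)-3,7-dimethyldeca-2,6,9-trien-1-yl acetate | CC(=O)OC/C=C(\C)CC/C=C(\C)CC=C | intermediate
6 | (2E,6E)-3,7-dimethyldeca-2,6,9-trien-1-ol | OC/C=C(\C)CC/C=C(\C)CC=C | intermediate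
7 | (2E,6E)-3,7-dimethyldeca-2,6,9-trienal | O=C/C=C(\C)CC/C=C(\C)CC=C | intermediate
8 | 3-methylbuta-1,2-diene | CC(C)=C=C | starting material
9 | (+)-diisopinocampheylborane, both isopinocampheyl groups of the (−)-α-pinene series | B([C@H]1C[C@H]2C[C@@H]([C@@H]1C)C2(C)C)[C@H]1C[C@H]2C[C@@H]([C@@H]1C)C2(C)C | starting material
10 | (3-methylbut-2-en-1-yl)diisopinocampheylborane | CC(C)=CCB([C@H]1C[C@H]2C[C@@H]([C@@H]1C)C2(C)C)[C@H]1C[C@H]2C[C@@H]([C@@H]1C)C2(C)C | intermediate
11 | diisopinocampheylborinate (B–O ester) of alcohol 12 | C=CC(C)(C)[C@@H](OB([C@H]1C[C@H]2C[C@@H]([C@@H]1C)C2(C)C)[C@H]1C[C@H]2C[C@@H]([C@@H]1C)C2(C)C)/C=C(\C)CC/C=C(\C)CC=C | intermediate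
12 | (4S,5E,9E)-3,3,6,10-tetramethyltrideca-1,5,9,12-tetraen-4-ol | C=CC(C)(C)[C@@H](O)/C=C(\C)CC/C=C(\C)CC=C | intermediate
13 | 4-methoxybenzoyl chloride | COc1ccc(C(Cl)=O)cc1 | starting material
14 | (4S,5E,9E)-3,3,6,10-tetramethyltrideca-1,5,9,12-tetraen-4-yl 4-methoxybenzoate | COc1ccc(C(=O)O[C@@H](/C=C(\C)CC/C=C(\C)CC=C)C(C)(C)C=C)cc1 | intermediate
15 | (4S,5E)-3,3,6-trimethyl-8-[(2R,3R)-3-methyl-3-(prop-2-en-1-yl)oxiran-2-yl]octa-1,5-dien-4-yl 4-methoxybenzoate | COc1ccc(C(=O)O[C@@H](/C=C(\C)CC[C@H]2O[C@]2(C)CC=C)C(C)(C)C=C)cc1 | intermediate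
16 | (1R,4E,6S,8E,11R)-4,7,7,11-tetramethyl-12-oxabicyclo[9.1.0]dodeca-4,8-dien-6-yl 4-methoxybenzoate (11-membered ring, C4=C5 olefin still present) | COc1ccc(C(=O)O[C@H]2/C=C(\C)CC[C@H]3O[C@]3(C)C/C=C/C2(C)C)cc1 | intermediate
17 | (1R,4E,6S,11R)-4,7,7,11-tetramethyl-12-oxabicyclo[9.1.0]dodec-4-en-6-yl 4-methoxybenzoate | COc1ccc(C(=O)O[C@H]2/C=C(\C)CC[C@H]3O[C@]3(C)CCCC2(C)C)cc1 | target

**Step count**

Total steps: 10. Longest linear sequence: 10 steps (from geranyl acetate 1).

**Steps most likely to fail**

Step 9 (ring closure). What may go wrong is intermolecular metathesis through the unhindered allyl terminus, so that dimers and oligomers form faster than the strained 11-membered ring, or loss of catalyst activity through chelation by the epoxide and ester oxygens. The fallback closes the ring before the epoxide is present. It sets out from 14: the same metathesis is run on the all-olefin ester, whose E-olefins fold the chain as in the parent humulene ring and which has no epoxide oxygen, to give (1S,2E,6E,9E)-3,7,11,11-tetramethylcycloundeca-2,6,9-trien-1-yl 4-methoxybenzoate F1. Shi epoxidation of F1 with the ketone and oxidant of step 8 should then take the C1=C2 olefin, the only electron-rich trisubstituted one in the ring (C8=C9 is deactivated by the ester, C4=C5 is disubstituted and neopentylic). The fallback comes back to the route at 16.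

Step 8 (epoxidation). What may go wrong is oxidation at a wrong olefin of the tetraene or a second epoxidation, and saponification of the aryl ester in the basic aqueous medium. The fallback moves the epoxidation three steps earlier and carries the epoxide through. It sets out from 5, where only one unhindered, non-deactivated trisubstituted olefin is present and no aryl ester yet: Shi epoxidation gives (2E)-3-methyl-5-[(2R,3R)-3-methyl-3-(prop-2-en-1-yl)oxiran-2-yl]pent-2-en-1-yl acetate F2. Methanolysis with K2CO3 gives (2E)-3-methyl-5-[(2R,3R)-3-methyl-3-(prop-2-en-1-yl)oxiran-2-yl]pent-2-en-1-ol F3, and MnO2 gives (2E)-3-methyl-5-[(2R,3R)-3-methyl-3-(prop-2-en-1-yl)oxiran-2-yl]pent-2-enal F4. Reverse prenylation with the borane 10 as in step 6 passes through the diisopinocampheylborinate of the epoxy carbinol F5 and, after oxidative work-up, gives (4S,5E)-3,3,6-trimethyl-8-[(2R,3R)-3-methyl-3-(prop-2-en-1-yl)oxiran-2-yl]octa-1,5-dien-4-ol F6. Acylation of F6 with 13 as in step 7 comes back to the route at 15.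

Step 10 (saturation of C4=C5). What may go wrong is hydrogen transfer to the neopentylic olefin being so slow that diimide disproportionates before the reduction is complete, or loss of selectivity when the reagent is forced. The fallback replaces the metal-free pericyclic transfer by homogeneous catalytic hydrogenation. It sets out from 16: H2 (1 atm) with Wilkinson's catalyst RhCl(PPh3)3 (monovalent rhodium) in benzene–ethanol at rt, where selection is by steric access to the metal, should reduce the disubstituted olefin and leave the trisubstituted allylic-ester olefin and the epoxide. It arrives directly at 17.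

**Further compounds**

F1 | step 9 | (1S,2E,6E,9E)-3,7,11,11-tetramethylcycloundeca-2,6,9-trien-1-yl 4-methoxybenzoate | COc1ccc(C(=O)O[C@H]2/C=C(\C)CC/C=C(\C)C/C=C/C2(C)C)cc1
F2 | step 8 | (2E)-3-methyl-5-[(2R,3R)-3-methyl-3-(prop-2-en-1-yl)oxiran-2-yl]pent-2-en-1-yl acetate | CC(=O)OC/C=C(\C)CC[C@H]1O[C@]1(C)CC=C
F3 | step 8 | (2E)-3-methyl-5-[(2R,3R)-3-methyl-3-(prop-2-en-1-yl)oxiran-2-yl]pent-2-en-1-ol | OC/C=C(\C)CC[C@H]1O[C@]1(C)CC=C
F4 | step 8 | (2E)-3-methyl-5-[(2R,3R)-3-methyl-3-(prop-2-en-1-yl)oxiran-2-yl]pent-2-enal | O=C/C=C(\C)CC[C@H]1O[C@]1(C)CC=C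
F5 | step 8 | diisopinocampheylborinate (B–O ester) of alcohol F6 | C=CC(C)(C)[C@@H](OB([C@H]1C[C@H]2C[C@@H]([C@@H]1C)C2(C)C)[C@H]1C[C@H]2C[C@@H]([C@@H]1C)C2(C)C)/C=C(\C)CC[C@H]1O[C@]1(C)CC=C
F6 | step 8 | (4S,5E)-3,3,6-trimethyl-8-[(2R,3R)-3-methyl-3-(prop-2-en-1-yl)oxiran-2-yl]octa-1,5-dien-4-ol | C=CC(C)(C)[C@@H](O)/C=C(\C)CC[C@H]1O[C@]1(C)CC=C
F0 | step 10 | none | none
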